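**Plan**

1. Retrosynthesis: the two ring B bromines (C2'–Br, C4'–Br) are removed first, the C1–OH bond is traced back to a C1–B bond, and ring A is then cut at C2–C3 and C6–C1.
2. Enabling feature: in ring A, C3, C4, C5 and C6 carry Br, Br, Br and H, which is the four-carbon frame of 2,3,4-tribromothiophene 1,1-dioxide; the two oxygen-bearing carbons C1 (OH) and C2 (OAr) are the two carbons of an alkyne, a phenoxyethynyl boronate.
3. Forward, diene: tetrabromothiophene → 2,3,4-tribromothiophene → its 1,1-dioxide. Forward, dienophile: phenol + trichloroethylene → dichlorovinyl ether → boryl ynol ether; ring B comes in as plain phenoxy because n-BuLi is used.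
4. Ring A is the only ring that is built. It arises in step 5 by [4+2] cycloaddition and loss of SO2; then C–B → C–OH, acetate protection, dibromination of ring B (C4', then C2') and deacetylation.
5. Stereochemistry: the target has no stereocentre. What must be controlled is regiochemistry: in step 5 by the polarised alkyne and by sterics, in step 8 by the ether oxygen directing on ring B while ring A is deactivated.

Key step: step 5

Remark: dioxide 5 has one unsubstituted carbon next to sulfur; it is assumed to be isolable for a short time like its tetrabromo and 3,4-dibromo relatives, and is made just before step 5.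

**Route**

Step 1
Reactants: 1 tetrabromothiophene
Product: 3 2,3,4-tribromothiophene, via 3,4,5-tribromo-2-thienyllithium 2 (not isolated)
Conditions: n-BuLi (1.0 equiv), THF, −78 °C; then MeOH, −78 °C to rt
Reagents that add atoms: none
Why: Bromine–lithium exchange is fastest at a position next to sulfur, where the thienyllithium is best stabilised, so one equivalent of n-BuLi at low temperature should remove a single alpha bromine, and protonation then gives the tribromide (halogen–metal exchange and protonolysis).

Step 2
Reactants: 3 2,3,4-tribromothiophene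
Product: 5 2,3,4-tribromothiophene 1,1-dioxide, via 2,3,4-tribromothiophene 1-oxide 4 (not isolated)
Conditions: urea·H2O2 (5 equiv), (CF3CO)2O (4 equiv), MeCN/CH2Cl2, 0 °C to rt
Reagents that add atoms: trifluoroperacetic acid OOC(=O)C(F)(F)F, made in the flask from hydrogen peroxide OO (as its urea adduct) and trifluoroacetic anhydride O=C(OC(=O)C(F)(F)F)C(F)(F)F; it supplies both sulfone oxygens
Why: Trifluoroperacetic acid, the most electrophilic common peracid, should oxidise the weakly nucleophilic sulfur of a halogenated thiophene (sulfur oxidation, as practised on tetrachloro- and tetrabromothiophene), and since sulfoxide 4 is oxidised faster than the aromatic thiophene the reaction should run through to the dioxide.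

Step 3
Reactants: 6 phenol; 7 trichloroethylene
Product: 9 (E)-1,2-dichlorovinyl phenyl ether, via dichloroacetylene 8 (not isolated)
Conditions: K2CO3 (2 equiv), trichloroethylene (2 equiv), DMF, 70 °C
Reagents that add atoms: none
Why: Base-induced dehydrochlorination of trichloroethylene gives dichloroacetylene in solution, and phenoxide adds to it with anti delivery of oxygen and hydrogen (nucleophilic addition to a haloalkyne), which sets the E geometry with the two chlorines trans.

Step 4
Reactants: 9 (E)-1,2-dichlorovinyl phenyl ether; 10 2-isopropoxy-4,4,5,5-tetramethyl-1,3,2-dioxaborolane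
Product: 14 4,4,5,5-tetramethyl-2-(phenoxyethynyl)-1,3,2-dioxaborolane, via chloro(phenoxy)ethyne 11 (not isolated), via lithium phenoxyethynide 12 (not isolated), via lithium isopropoxy(phenoxyethynyl)pinacolborate 13 (not isolated)
Conditions: n-BuLi (2.05 equiv), THF, −78 to −40 °C; then 10 (1.1 equiv), −78 °C; then HCl (2 M in Et2O, 1.1 equiv), −78 °C to rt; LiCl filtered off under argon
Reagents that add atoms: none
Why: n-BuLi should first eliminate HCl and then exchange the alkynyl chlorine for lithium (the dichlorovinyl ether route to aryl ynol ethers), and the acetylide adds to the borate ester to give an ate complex from which anhydrous HCl removes isopropoxide (acetylide borylation with acid release of the alkynylboronate).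

Step 5
Reactants: 5 2,3,4-tribromothiophene 1,1-dioxide; 14 4,4,5,5-tetramethyl-2-(phenoxyethynyl)-1,3,2-dioxaborolane
Product: 16 2-(3,4,5-tribromo-2-phenoxyphenyl)-4,4,5,5-tetramethyl-1,3,2-dioxaborolane, via bridged sulfone cycloadduct 15 (not isolated)
Conditions: 14 (1.5 equiv), toluene, 60 to 90 °C, argon, slow addition of 5
Reagents that add atoms: none
Why: Proposed new method: the electron-poor cyclic diene of sulfone 5 and the push–pull alkyne 14 should combine in a concerted but asynchronous inverse-electron-demand [4+2] cycloaddition across the two carbons next to sulfur, and the strained 7-thiabicyclo[2.2.1]heptadiene 7,7-dioxide 15 should then lose SO2 irreversibly by cheletropic extrusion. The closest known reaction types are the cycloaddition/SO2-extrusion benzannulation of tetrahalothiophene 1,1-dioxides with alkynes and the [4+2]/extrusion benzannulation of alkynyl pinacolboronates with electron-poor cyclic dienes such as 2-pyrones; the pairing of a halothiophene dioxide with a boryl ynol ether is the untested part. Ring A is closed by an intermolecular [4+2] cycloaddition that forms the C2–C3 and C6–C1 bonds of the target in one operation, and it becomes aromatic when the sulfur bridge leaves. No stereocentre remains, because the two bridgehead centres of 15 disappear on extrusion. The step needs regioselectivity: the boron-bearing alkyne carbon is the nucleophilic end (beta to oxygen, alpha to the pi-accepting boron) and should lead the bonding to the hydrogen-bearing carbon next to sulfur, the less hindered terminus, which leaves the developing negative charge at the other terminus where sulfonyl and bromine stabilise it, and the bulky pinacolboryl group also avoids the brominated bridgehead. Slow addition of 5 to an excess of 14 should hold back self-dimerisation of the dioxide.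

Step 6
Reactants: 16 2-(3,4,5-tribromo-2-phenoxyphenyl)-4,4,5,5-tetramethyl-1,3,2-dioxaborolane
Product: 18 3,4,5-tribromo-2-phenoxyphenol, via aryl pinacol borate 17 (not isolated)
Conditions: H2O2 (30% aq, 3 equiv), THF, pH 7 phosphate buffer, 0 °C to rt
Reagents that add atoms: hydrogen peroxide OO
Why: Hydroperoxide adds to boron and the aryl group migrates from boron to oxygen at the same carbon (oxidation of an arylboronic ester), and the borate ester 17 hydrolyses in the aqueous medium, so the hydroxyl appears exactly at C1.

Step 7
Reactants: 18 3,4,5-tribromo-2-phenoxyphenol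
Product: 19 3,4,5-tribromo-2-phenoxyphenyl acetate
Conditions: Ac2O (1.5 equiv), pyridine, DMAP (cat.), CH2Cl2, rt
Reagents that add atoms: acetic anhydride CC(=O)OC(C)=O
Why: DMAP-catalysed O-acylation should be clean on this acidic phenol, and the acetate removes the strong activation that a free hydroxyl would give to C6 of ring A in the bromination that follows.

Step 8
Reactants: 19 3,4,5-tribromo-2-phenoxyphenyl acetate
Product: 21 3,4,5-tribromo-2-(2,4-dibromophenoxy)phenyl acetate, via 4'-monobromo acetate 20 (not isolated)
Conditions: Br2 (2.2 equiv), FeBr3 (5 mol%), CH2Cl2, 0 °C to rt, dark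
Reagents that add atoms: bromine BrBr
Why: In this electrophilic aromatic bromination the ether oxygen should direct the first bromine para and the second ortho on ring B, while ring A, with three bromines and an acetoxy group, is strongly deactivated at its only free position, and a third bromination of the twice-deactivated ring B should be slow enough to be stopped by stoichiometry.

Step 9
Reactants: 21 3,4,5-tribromo-2-(2,4-dibromophenoxy)phenyl acetate
Product: 22 3,4,5-tribromo-2-(2,4-dibromophenoxy)phenol
Conditions: HCl (1.25 M in MeOH), THF, 40 °C
Reagents that add atoms: none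
Why: Acid-catalysed methanolysis (transesterification) should remove the aryl acetate as methyl acetate and leave the aryl bromides and the diaryl ether untouched.

**Compound list**

1 | tetrabromothiophene | Brc1sc(Br)c(Br)c1Br | starting material
2 | (3,4,5-tribromothiophen-2-yl)lithium | [Li]c1sc(Br)c(Br)c1Br | intermediate
3 | 2,3,4-tribromothiophene | Brc1scc(Br)c1Br | intermediate
4 | 2,3,4-tribromothiophene 1-oxide (racemic at sulfur) | O=S1C=C(Br)C(Br)=C1Br | intermediate
5 | 2,3,4-tribromothiophene 1,1-dioxide | O=S1(=O)C=C(Br)C(Br)=C1Br | intermediate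
6 | phenol | Oc1ccccc1 | starting material
7 | trichloroethylene | ClC=C(Cl)Cl | starting material
8 | dichloroacetylene | ClC#CCl | intermediate
9 | (E)-1,2-dichlorovinyl phenyl ether | Cl/C=C(/Cl)Oc1ccccc1 | intermediate
10 | 2-isopropoxy-4,4,5,5-tetramethyl-1,3,2-dioxaborolane | CC(C)OB1OC(C)(C)C(C)(C)O1 | starting material
11 | chloro(phenoxy)ethyne | ClC#COc1ccccc1 | intermediate
12 | lithium phenoxyethynide | [Li]C#COc1ccccc1 | intermediate
13 | lithium isopropoxy(phenoxyethynyl)pinacolborate | [Li+].CC(C)O[B-]1(C#COc2ccccc2)OC(C)(C)C(C)(C)O1 | intermediate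
14 | 4,4,5,5-tetramethyl-2-(phenoxyethynyl)-1,3,2-dioxaborolane | CC1(C)OB(C#COc2ccccc2)OC1(C)C | intermediate
15 | 1,2,3-tribromo-6-phenoxy-5-(4,4,5,5-tetramethyl-1,3,2-dioxaborolan-2-yl)-7-thiabicyclo[2.2.1]hepta-2,5-diene 7,7-dioxide (racemic; bridgehead configurations fixed by the bicycle) | O=S1(=O)C2(Br)C(Br)=C(Br)C1C(B3OC(C)(C)C(C)(C)O3)=C2Oc4ccccc4 | intermediate
16 | 2-(3,4,5-tribromo-2-phenoxyphenyl)-4,4,5,5-tetramethyl-1,3,2-dioxaborolane | CC1(C)OB(OC1(C)C)c1cc(Br)c(Br)c(Br)c1Oc1ccccc1 | intermediate
17 | 4,4,5,5-tetramethyl-2-(3,4,5-tribromo-2-phenoxyphenoxy)-1,3,2-dioxaborolane | CC1(C)OB(Oc2cc(Br)c(Br)c(Br)c2Oc2ccccc2)OC1(C)C | intermediate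
18 | 3,4,5-tribromo-2-phenoxyphenol | Oc1cc(Br)c(Br)c(Br)c1Oc1ccccc1 | intermediate
19 | 3,4,5-tribromo-2-phenoxyphenyl acetate | CC(=O)Oc1cc(Br)c(Br)c(Br)c1Oc1ccccc1 | intermediate
20 | 3,4,5-tribromo-2-(4-bromophenoxy)phenyl acetate | CC(=O)Oc1cc(Br)c(Br)c(Br)c1Oc1ccc(Br)cc1 | intermediate
21 | 3,4,5-tribromo-2-(2,4-dibromophenoxy)phenyl acetate | CC(=O)Oc1cc(Br)c(Br)c(Br)c1Oc1ccc(Br)cc1Br | intermediate
22 | 3,4,5-tribromo-2-(2,4-dibromophenoxy)phenol | Oc1cc(Br)c(Br)c(Br)c1Oc1ccc(Br)cc1Br | target

**Count**

Total steps: 9. Longest linear sequence: 7 steps (steps 1, 2, 5, 6, 7, 8, 9; the alkyne branch through steps 3 and 4 is equally long).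

**Steps most likely to fail**

1. Step 5. The cycloaddition may bond in the reverse orientation, or it may turn stepwise and close a four-membered ring from a zwitterion, or the dioxide may dimerise faster than it meets the alkyne. The fallback uses known chemistry only and builds no ring. It sets out from phenol 6 and comes back to the route at phenol 18. Ullmann ether coupling of 6 with commercial 2-bromo-4-nitroanisole (CuI, picolinic acid, K3PO4, DMSO, 90 °C) should give 1-methoxy-4-nitro-2-phenoxybenzene F1. Reduction with Fe powder and NH4Cl in aqueous ethanol should give 4-methoxy-3-phenoxyaniline F2. NBS (2 equiv, MeCN, 0 °C) should brominate both positions ortho to the amino group, which outranks every other director present, to give 2,6-dibromo-4-methoxy-3-phenoxyaniline F3. A Sandmeyer bromination (t-BuONO, CuBr2, MeCN, 60 °C) replaces the amino group and should give 1,2,3-tribromo-5-methoxy-4-phenoxybenzene F4. BBr3 in CH2Cl2 then cleaves the methyl ether only and delivers 18, from which steps 7 to 9 follow unchanged.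

2. Step 4. The C(sp)–B bond may be lost by protodeboronation, or the ynol ether may be hydrated, while the ate complex is opened with HCl and during isolation. The fallback replaces boron by a neutral silicon marker. It sets out from dichlorovinyl ether 9 and comes back at phenol 18. Acetylide 12 is generated from 9 as in step 4 and quenched with chlorodimethylsilane, which needs no acid and should give distillable dimethyl(phenoxyethynyl)silane F5. Heating F5 with dioxide 5 in toluene should give, through the bridged sulfone adduct 1,2,3-tribromo-5-(dimethylsilyl)-6-phenoxy-7-thiabicyclo[2.2.1]hepta-2,5-diene 7,7-dioxide F6 and loss of SO2, dimethyl(3,4,5-tribromo-2-phenoxyphenyl)silane F7. The silicon supports the same polarisation of the alkyne, since it stabilises positive charge on the oxygen-bearing carbon. Tamao–Fleming oxidation of the Si–H silane (H2O2, KF, KHCO3, THF/MeOH) then gives 18.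

3. Step 8. Control over the degree of bromination of ring B may be lost (stopping at one bromine or running on to three). HBr or FeBr3 may also cleave the acetate, after which ring A would brominate at C6. The fallback changes both the protecting group and the mode of bromination. It sets out from phenol 18 and comes back at target 22. Tf2O and pyridine in CH2Cl2 should give 3,4,5-tribromo-2-phenoxyphenyl trifluoromethanesulfonate F8, whose sulfonate is inert to acid and deactivates ring A further. Br2 (1 equiv, CH2Cl2, 0 °C) should give the para bromide 3,4,5-tribromo-2-(4-bromophenoxy)phenyl trifluoromethanesulfonate F9, which is isolated and checked. A second, separately dosed bromination (Br2, 1.1 equiv, FeBr3 cat.) should give 3,4,5-tribromo-2-(2,4-dibromophenoxy)phenyl trifluoromethanesulfonate F10. Aqueous Et4NOH in dioxane at rt then cleaves the S–O bond and releases 22.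

**Further compounds**

F1 | step 5 | 1-methoxy-4-nitro-2-phenoxybenzene | COc1ccc(cc1Oc1ccccc1)[N+](=O)[O-]
F2 | step 5 | 4-methoxy-3-phenoxyaniline | COc1ccc(N)cc1Oc1ccccc1
F3 | step 5 | 2,6-dibromo-4-methoxy-3-phenoxyaniline | COc1cc(Br)c(N)c(Br)c1Oc1ccccc1
F4 | step 5 | 1,2,3-tribromo-5-methoxy-4-phenoxybenzene | COc1cc(Br)c(Br)c(Br)c1Oc1ccccc1
F5 | step 4 | dimethyl(phenoxyethynyl)silane | C[SiH](C)C#COc1ccccc1
F6 | step 4 | 1,2,3-tribromo-5-(dimethylsilyl)-6-phenoxy-7-thiabicyclo[2.2.1]hepta-2,5-diene 7,7-dioxide (racemic) | O=S1(=O)C2(Br)C(Br)=C(Br)C1C([SiH](C)C)=C2Oc1ccccc1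
F7 | step 4 | dimethyl(3,4,5-tribromo-2-phenoxyphenyl)silane | C[SiH](C)c1cc(Br)c(Br)c(Br)c1Oc1ccccc1
F8 | step 8 | 3,4,5-tribromo-2-phenoxyphenyl trifluoromethanesulfonate | O=S(=O)(Oc1cc(Br)c(Br)c(Br)c1Oc1ccccc1)C(F)(F)F
F9 | step 8 | 3,4,5-tribromo-2-(4-bromophenoxy)phenyl trifluoromethanesulfonate | O=S(=O)(Oc1cc(Br)c(Br)c(Br)c1Oc1ccc(Br)cc1)C(F)(F)F
F10 | step 8 | 3,4,5-tribromo-2-(2,4-dibromophenoxy)phenyl trifluoromethanesulfonate | O=S(=O)(Oc1cc(Br)c(Br)c(Br)c1Oc1ccc(Br)cc1Br)C(F)(F)F
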